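## Retrosynthetic overview
1. Ring C, the C2–C3 bond and both stereocentres come from the last step. It is an enantioconvergent seven- to six-membered ring contraction of a racemic 2-aryl-1,3-benzodioxepin-5-one, in which the acetal carbon shifts from O to the neighbouring CH2 carbon.
2. The seven-membered acetal is made from 4-hydroxybenzaldehyde (p-cresol + O2) and the ω-hydroxyketone of ring A (two C–O bonds).
3. The ω-hydroxyketone is made from the aryllithium of MOM-protected 2,4-diprenylresorcinol and the Weinreb amide of glycolic acid.
4. The diprenyl arene is made from resorcinol and two prenyl bromides by iterative directed ortho-metalation.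
5. Ring order: rings A and B are bought as arenes. The dioxepinone ring is closed first and contracted to ring C last.

Assumption: the sense of induction of the new step 6 cannot be known in advance, so TRIP is used as the enantiomer that gives the (2R,3R) series.

Abbreviations:
- prenyl = 3-methylbut-2-en-1-yl
- MOM = methoxymethyl
- TRIP = 3,3'-bis(2,4,6-triisopropylphenyl)-1,1'-binaphthyl-2,2'-diyl hydrogen phosphate
- PPTS = pyridinium p-toluenesulfonate

## Route

Step 1
Reactants: 1 p-cresol (4-methylphenol)
Product: 2 4-hydroxybenzaldehyde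
Conditions: O2 (1 atm), CoCl2 (1 mol%), NaOH (3 equiv), MeOH, 60 °C; then aq HCl
Reagents that add atoms: dioxygen, O=O
Why: Cobalt-catalysed, base-mediated benzylic autoxidation takes the cresolate through its p-quinone methide and the methanol adducts to the aldehyde, whose phenoxide is a deactivated vinylogous carboxylate that resists over-oxidation; no stereocentre is formed.

Step 2
Reactants: 3 resorcinol
Product: 4 1,3-bis(methoxymethoxy)benzene
Conditions: NaH (2.4 equiv), MOMCl (2.4 equiv), DMF, 0 °C to rt
Reagents that add atoms: chloromethyl methyl ether (MOMCl), COCCl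
Why: Williamson-type O-alkylation of the bis-phenoxide gives the bis-MOM ether, which shields both phenols from organolithiums and directs all three later metalations; no stereocentre is formed.

Step 3
Reactants: 4 1,3-bis(methoxymethoxy)benzene; 5 prenyl bromide (1-bromo-3-methylbut-2-ene)
Product: 9 1,3-bis(methoxymethoxy)-2,4-diprenylbenzene, via 2-lithio-1,3-bis(methoxymethoxy)benzene 6 (not isolated), via 1,3-bis(methoxymethoxy)-2-prenylbenzene 7 (not isolated), via 4-lithio-1,3-bis(methoxymethoxy)-2-prenylbenzene 8 (not isolated)
Conditions: n-BuLi (1.05 equiv), THF, 0 °C; 5 (1.0 equiv), −78 °C to rt; then n-BuLi (1.2 equiv), TMEDA, 0 °C; 5 (1.3 equiv), −78 °C to rt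
Reagents that add atoms: n-butyllithium, [Li]CCCC (gives only the lithium of 6 and 8; no reagent atom stays in 9)
Why: In this iterative directed ortho-metalation and SN2 allylation the first lithiation goes to C2 between the two MOM ethers, the second goes to C4 next to one MOM ether, and each aryllithium attacks the unhindered primary carbon of prenyl bromide, so only linear prenyl groups form; no stereocentre is formed.

Step 4
Reactants: 9 1,3-bis(methoxymethoxy)-2,4-diprenylbenzene; 10 2-hydroxy-N-methoxy-N-methylacetamide
Product: 14 1-(2,4-dihydroxy-3,5-diprenylphenyl)-2-hydroxyethanone, via 6-lithio-1,3-bis(methoxymethoxy)-2,4-diprenylbenzene 11 (not isolated), via chloromagnesium alkoxide 12 (not isolated), via bis-MOM ketol 13 (not isolated)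
Conditions: 9, n-BuLi (1.1 equiv), TMEDA, THF, 0 °C; added to 10 + i-PrMgCl (1.0 equiv), THF, −78 to 0 °C; then 3 M HCl in MeOH, 40 °C
Reagents that add atoms: n-butyllithium, [Li]CCCC (lithium of 11 only); isopropylmagnesium chloride, CC(C)[Mg]Cl (MgCl of 12 only); no reagent atom stays in 14
Why: Directed ortho-metalation at the only C–H next to a MOM ether is followed by a Weinreb ketone synthesis on the pre-formed alkoxide 12 (stable chelate, no over-addition, no OH protecting group) and by acid methanolysis of both MOM acetals in the quench, conditions that ortho-prenylphenols routinely survive; no stereocentre is formed.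

Step 5
Reactants: 14 1-(2,4-dihydroxy-3,5-diprenylphenyl)-2-hydroxyethanone; 2 4-hydroxybenzaldehyde
Product: 16 rac-8-hydroxy-2-(4-hydroxyphenyl)-7,9-diprenyl-2H-1,3-benzodioxepin-5(4H)-one, via 4-(dimethoxymethyl)phenol 15 (not isolated)
Conditions: 2 (1.2 equiv), HC(OMe)3 (1.3 equiv), PPTS (2 mol%), MeOH, rt, evaporate; then 14, PPTS (5 mol%), 5 Å MS, toluene (0.01 M), 40 °C; Et3N quench, basic alumina plug
Reagents that add atoms: trimethyl orthoformate, COC(OC)OC (gives only the two methoxy groups of 15; none of its atoms stays in 16)
Why: In this acid-catalysed transacetalisation the p-hydroxyphenyl acetal exchanges easily through its alkoxy quinone methide form, the primary OH of 14 enters first and the ortho phenol then closes the seven-membered ring, with sieves removing methanol and high dilution favouring ring over oligomer; the new acetal centre is racemic, which is harmless because step 6 erases it.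

Step 6
Reactants: 16 rac-8-hydroxy-2-(4-hydroxyphenyl)-7,9-diprenyl-2H-1,3-benzodioxepin-5(4H)-one
Product: 18 lespeflorin B2, (2R,3R)-3,7-dihydroxy-2-(4-hydroxyphenyl)-6,8-diprenylchroman-4-one, via aryloxy p-quinone methide ketol 17 (not isolated)
Conditions: the appropriate TRIP enantiomer (10 mol%), 4 Å MS, toluene (0.02 M), 40 °C, N2
Reagents that add atoms: none
Why: Proposed new method: the chiral phosphoric acid places its proton in the O3/C5=O pocket of 16 and the C2–O3 bond ionises with push from the free 4-hydroxyphenyl group to give achiral 17, so the acetal centre is erased and both enantiomers converge; the same acid then enolises the freed ketol to its Z-enediol, and the phosphate, bridging the enediol O–H and the quinone methide oxygen, steers a 6-(enolendo) 1,6-addition of C4 onto C2 through a half-chair with the aryl group pseudo-equatorial, so that C2 has moved from O3 to the neighbouring carbon (a stepwise ionic 1,2-shift and seven- to six-membered ring contraction in which C4 of 16 becomes C3 of 18), setting C2 and C3 together as the (2R,3R)-trans isomer, which is also the thermodynamic diastereomer, while every C–O ionisation stays reversible and only C–C formation is irreversible; because the electrophile is a neutral quinone methide and not a free oxocarbenium ion, the prenyl alkenes should stay out of the reaction; the closest known reaction types are the acid-catalysed Petasis–Ferrier and aza-Petasis–Ferrier O-to-C rearrangements, the [1,2]-Wittig rearrangement of acetals, phosphoric-acid enol catalysis, and phosphoric-acid-catalysed 1,6-additions to p-quinone methides made in situ.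

## Compound list
1 | p-cresol | Cc1ccc(O)cc1 | starting material
2 | 4-hydroxybenzaldehyde | O=Cc1ccc(O)cc1 | intermediate
3 | resorcinol | Oc1cccc(O)c1 | starting material
4 | 1,3-bis(methoxymethoxy)benzene | COCOc1cccc(OCOC)c1 | intermediate
5 | prenyl bromide | CC(C)=CCBr | starting material
6 | 2-lithio-1,3-bis(methoxymethoxy)benzene | [Li]c1c(OCOC)cccc1OCOC | intermediate
7 | 1,3-bis(methoxymethoxy)-2-prenylbenzene | CC(C)=CCc1c(OCOC)cccc1OCOC | intermediate
8 | 4-lithio-1,3-bis(methoxymethoxy)-2-prenylbenzene | [Li]c1ccc(OCOC)c(CC=C(C)C)c1OCOC | intermediate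
9 | 1,3-bis(methoxymethoxy)-2,4-diprenylbenzene | CC(C)=CCc1ccc(OCOC)c(CC=C(C)C)c1OCOC | intermediate
10 | 2-hydroxy-N-methoxy-N-methylacetamide | CON(C)C(=O)CO | starting material
11 | 6-lithio-1,3-bis(methoxymethoxy)-2,4-diprenylbenzene | [Li]c1cc(CC=C(C)C)c(OCOC)c(CC=C(C)C)c1OCOC | intermediate
12 | chloromagnesium alkoxide of 10 | CON(C)C(=O)CO[Mg]Cl | intermediate
13 | 1-[2,4-bis(methoxymethoxy)-3,5-diprenylphenyl]-2-hydroxyethanone | COCOc1c(CC=C(C)C)cc(C(=O)CO)c(OCOC)c1CC=C(C)C | intermediate
14 | 1-(2,4-dihydroxy-3,5-diprenylphenyl)-2-hydroxyethanone | OCC(=O)c1cc(CC=C(C)C)c(O)c(CC=C(C)C)c1O | intermediate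
15 | 4-(dimethoxymethyl)phenol | COC(OC)c1ccc(O)cc1 | intermediate
16 | rac-8-hydroxy-2-(4-hydroxyphenyl)-7,9-diprenyl-2H-1,3-benzodioxepin-5(4H)-one | O=C1COC(c2ccc(O)cc2)Oc2c(CC=C(C)C)c(O)c(CC=C(C)C)cc21 | intermediate
17 | 4-{[2-(hydroxyacetyl)-5-hydroxy-4,6-diprenylphenoxy]methylidene}cyclohexa-2,5-dien-1-one | O=C1C=CC(=COc2c(CC=C(C)C)c(O)c(CC=C(C)C)cc2C(=O)CO)C=C1 | intermediate
18 | lespeflorin B2, (2R,3R) | CC(C)=CCc1cc2c(c(CC=C(C)C)c1O)O[C@H](c1ccc(O)cc1)[C@@H](O)C2=O | target

## Count and risks
Total steps: 6. Longest linear sequence: 5 (3 → 4 → 9 → 14 → 16 → 18).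

**Step 6, the new ring contraction.**
- Risks: enolisation of the freed ketol may be too slow. A protonated quinone methide may be caught by the neighbouring prenyl alkene (oxonium-ene). Remote binding of the catalyst may give low ee. Long reaction times may erode C2 and C3.
- The fallback uses known chemistry, sets out from 9 and 2, and comes back at 18.
  - 9 is lithiated as in step 4 and acylated with N-methoxy-N-methylacetamide to give 1-[2,4-bis(methoxymethoxy)-3,5-diprenylphenyl]ethanone F1.
  - 2 is protected with NaH and MOMCl as 4-(methoxymethoxy)benzaldehyde F2.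
  - Claisen–Schmidt condensation (KOH, EtOH) joins them to the (E)-chalcone F3.
  - Juliá–Colonna epoxidation (poly-L-leucine, urea–H2O2, DBU, THF) is nucleophilic and therefore ignores the prenyl alkenes. It gives the (2R,3S)-epoxyketone F4.
  - HCl in MeOH removes the three MOM groups, and the freed ortho phenol opens the epoxide at the benzylic carbon. The Cα–O bond is retained as the 3R carbinol and the trans ring closes to 18.

**Step 5, the seven-membered aryl alkyl acetal.**
- Risks: the equilibrium may favour open or oligomeric acetals, because the ortho phenol is hydrogen-bonded to the ketone. The product is labile on silica. PPTS may already start a racemic ring contraction.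
- The fallback replaces the equilibrium exchange by a kinetic, irreversible silyl-transfer (Noyori-type) acetalisation. It sets out from 14 and 2 and comes back at 16.
  - TMSCl and Et3N convert 14 into 2-(trimethylsilyloxy)-1-[2,4-bis(trimethylsilyloxy)-3,5-diprenylphenyl]ethanone F5.
  - The same reagents convert 2 into 4-(trimethylsilyloxy)benzaldehyde F6.
  - TMSOTf (5 mol%) in CH2Cl2 at −78 °C joins them, with loss of the disiloxane, to 8-(trimethylsilyloxy)-2-[4-(trimethylsilyloxy)phenyl]-7,9-diprenyl-2H-1,3-benzodioxepin-5(4H)-one F7.
  - Brief methanolysis at 0 °C frees the two phenols to give 16.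

**Step 3, the one-pot double prenylation.**
- Risks: the second lithiation has only one directing group. It competes with deprotonation of the benzylic-allylic CH2 of 7 and with any leftover 5.
- The fallback fixes that position with a halogen and inverts the order of the two prenylations. It sets out from 4 and comes back at 9.
  - NBS (1 equiv, MeCN, 0 °C) gives 1-bromo-2,4-bis(methoxymethoxy)benzene F8.
  - Bromine–lithium exchange (n-BuLi, −78 °C) followed by 5 gives 2,4-bis(methoxymethoxy)-1-prenylbenzene F9.
  - The fast, doubly directed lithiation between the two MOM ethers (n-BuLi, 0 °C) followed by 5 gives 9.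

## Further compounds
F1 | step 6 | 1-[2,4-bis(methoxymethoxy)-3,5-diprenylphenyl]ethanone | CC(=O)c1cc(CC=C(C)C)c(OCOC)c(CC=C(C)C)c1OCOC
F2 | step 6 | 4-(methoxymethoxy)benzaldehyde | COCOc1ccc(C=O)cc1
F3 | step 6 | (E)-1-[2,4-bis(methoxymethoxy)-3,5-diprenylphenyl]-3-[4-(methoxymethoxy)phenyl]prop-2-en-1-one | COCOc1ccc(/C=C/C(=O)c2cc(CC=C(C)C)c(OCOC)c(CC=C(C)C)c2OCOC)cc1
F4 | step 6 | [2,4-bis(methoxymethoxy)-3,5-diprenylphenyl]{(2R,3S)-3-[4-(methoxymethoxy)phenyl]oxiran-2-yl}methanone | O1[C@@H](c2ccc(OCOC)cc2)[C@@H]1C(=O)c1cc(CC=C(C)C)c(OCOC)c(CC=C(C)C)c1OCOC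
F5 | step 5 | 2-(trimethylsilyloxy)-1-[2,4-bis(trimethylsilyloxy)-3,5-diprenylphenyl]ethanone | C[Si](C)(C)OCC(=O)c1cc(CC=C(C)C)c(O[Si](C)(C)C)c(CC=C(C)C)c1O[Si](C)(C)C
F6 | step 5 | 4-(trimethylsilyloxy)benzaldehyde | C[Si](C)(C)Oc1ccc(C=O)cc1
F7 | step 5 | 8-(trimethylsilyloxy)-2-[4-(trimethylsilyloxy)phenyl]-7,9-diprenyl-2H-1,3-benzodioxepin-5(4H)-one | O=C1COC(c2ccc(O[Si](C)(C)C)cc2)Oc2c(CC=C(C)C)c(O[Si](C)(C)C)c(CC=C(C)C)cc21
F8 | step 3 | 1-bromo-2,4-bis(methoxymethoxy)benzene | COCOc1ccc(Br)c(OCOC)c1
F9 | step 3 | 2,4-bis(methoxymethoxy)-1-prenylbenzene | COCOc1ccc(CC=C(C)C)c(OCOC)c1
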